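(The numbers in the tables were computed for substances that don't exist, noise included.)

Minutes are my unit here: I count how many lifetimes of the unused part of the charge, the part not yet in L, fit into the time asked.

| setting | theta | eta | larch | ash | alder | oak |
|---|---|---|---|---|---|---|
| X | 0.055 M | 0.055 M | 0.055 M | 0.055 M | 0.055 M | 0.055 M |
| Z | 0.67 mM | 16 mM | 0.50 mM | 1.5 mM | 4.0 mM | 12 mM |
| remark | run made earlier | run made earlier |  |  |  |  |
| time |  |  | 4.0 min | 4.0 min | 4.0 min | 4.0 min |

| run | time / min | L / % |
|---|---|---|
| theta | 0.250 | 0 |
| theta | 0.333 | 1 |
| theta | 0.500 | 2 |
| theta | 0.833 | 6 |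
| theta | 1.33 | 6 |
| theta | 2.00 | 7 |
| theta | 3.00 | 14 |
| eta | 0.167 | 17 |
| eta | 0.417 | 40 |
| eta | 0.833 | 57 |
| eta | 1.33 | 70 |
| eta | 1.50 | 70 |
| eta | 2.00 | 75 |
| eta | 3.00 | 79 |

(standard deviation of a reading: 1.5 percentage points)

- amount of L at the end, in percent of the X charged for larch, ash, alder, oak, in this order
- the shape of the row from first to last (hardly changes / falls, then rises / rises, then falls / rises all the way / falls all the way)

- the earlier runs were read with a standard deviation of 1.5 percentage points
- reactions considered so far: X + Z -> G + L; X + G -> L + G; Z -> D; X <-> E
- "hardly changes" means that all values lie within two and a half points (for a concentration: within two and a half percent of the largest)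

The start of eta gives the first link. The reading at 0.167 min puts the unused part at 83.0%, which reads as a capture lifetime of 0.896 min. I treat this as pseudo-first-order in X and let it stretch in inverse proportion to the charge of Z, taking each Z to leave one end. For oak that makes 1.20 min.

Later in eta the unused part falls more slowly, with a lifetime of 4.68 min. Since X <-> E is on the list, I read this as charge parked in E. Taking capture off leaves 3.79 min, the waiting lifetime: the time unused charge spends held back, added to capture once the parking has set in. The early and late lines of eta cross at 1.02 min. I keep that crossing time for the four new flasks: before it I count capture, and after it capture plus waiting, which for oak is 4.98 min.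

Over 4.0 min my row is 12.0%, 28.1%, 49.8% and 76.6%.

The weak link is stretching one eta reading down to small charges of Z, so I test it on theta, which I have not used. The reckoning gives 11.9% at 3.00 min, against a reading of 14%. The gap of 2.1 percentage points stands beside a scatter of 1.5 points, so this one reading does not break the link.

The forecast gives 15%, 36%, 60% and 78%, rises all the way: “the row keeps rising, with saturation”. It stands above mine at larch and at ash; the shape is the same.

    X + Z → G + L (k = 1.20 M⁻¹ s⁻¹)
    X + G → L + G, rate k2*[G]*[X] (k = 1.90 M⁻¹ s⁻¹)
    Z → D (k = 6.00 × 10⁻⁶ s⁻¹)
    X ⇌ E (K = 2.30, k = 0.0110 s⁻¹)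

The flask gives 9.75%, 25.5%, 50.6% and 78.8%, rises all the way. At 4.00 min oak holds 18.3% of the X charged as E against 2.93% as X. Starting from the 68.4% of L that oak holds at 2.00 min, a lifetime of waiting plus capture of 4.98 min reckons L at 78.9% at 4.00 min, and oak stands at 78.8%. Alder, with waiting plus capture of 7.37 min, goes over the same interval from 37.6% to a reckoned 52.4%, and alder stands at 50.6%.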